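(Readings and results stem from a simulated flask with constants of no real substance, and the scatter is random.)

The leftover struck me first: at 30 h the theta flask still held 129 mM of its Q, the limiting reagent by charge, though Z was charged at twice Q, so I chose to count what a flask gets through.

in all of them: L 0.400 mM
- theta: Q 200 mM; Z 400 mM
- delta: Q 80.0 mM; Z 280 mM
- zeta: Q 200 mM; Z 600 mM
- epsilon: Q 200 mM; Z 980 mM; time 30 h

| run | time / h | [G] / mM |
|---|---|---|
| theta run | 1.2 | 21.8 |
| theta run | 2.3 | 32.2 |
| theta run | 4.3 | 45.1 |
| theta run | 8.3 | 57.8 |
| theta run | 16 | 65.9 |
| theta run | 30 | 71.2 |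
| delta run | 1.2 | 9.2 |
| delta run | 2.3 | 12.8 |
| delta run | 4.3 | 18.1 |
| delta run | 8.3 | 24.2 |
| delta run | 16 | 32.2 |
| delta run | 30 | 36.7 |
| zeta run | 1.2 | 29.4 |
| zeta run | 2.3 | 42.2 |
| zeta run | 4.3 | 56.1 |
| zeta run | 8.3 | 70.8 |
| zeta run | 16 | 80.1 |
| zeta run | 30 | 85.4 |

(standard deviation of a reading: 0.6 mM)

- Overall: Q + Z -> G, with L as catalyst.
- Constant volume, constant temperature.
- Readings of a species count what is bound in complexes too.
- "The second partner" is Z.
- An order is taken over about fifteen percent of the charge, up and down.

- the exponent of [Z] in the starting rate at the charge of the theta run (at the point where two percent of the Q have become G)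
- the exponent of [Q] in the starting rate at the charge of the theta run (at the point where two percent of the Q have become G) (one fixed amount of G, the same in the runs compared)
- G in the epsilon run at 30 h, as a share of the Q charged

I kept one number per flask, 0.635 for theta: the half-life count, how many times the Q has been halved by 30 h, which is the logarithm to base two of Q charged over Q left. At the first reading the zeta flask held 1.35 times the G of the theta flask for 1.50 times the Z, and as that reading is a stretch of bending curve and no starting rate, I took Z as first order; the same reading in the delta flask, set over the theta one and divided by the Z ratio, gave me an order in Q of 0.552, a rough figure read at no fixed amount of G. Yet the zeta count was 0.803, a gain of 1.26 times, smaller than the Z ratio. I therefore guessed that Z was being lost faster the more of it there was, and assumed that equal factors in the Z charge add equal steps to the count, 0.416 half-lives per factor of e. From zeta to 980 mM in the epsilon flask that made 1.01 half-lives, or 50.3 % of the Q as G.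

The forecast, holding that “the stall does not fit a single equilibrium constant”, gave orders of 1 in Z and 1 in Q, and 51 %. The flask gave 1.0, 0.74 and 50.4 %, a count of 1.01, while my order in Q stood lower.

    L + Q ⇌ LQ, settled at all times (2.420 L mol⁻¹)
    LQ + Z → G + L (464.4 L mol⁻¹ h⁻¹)
    L + Q → Xa + Q (0.5724 L mol⁻¹ h⁻¹)
    2 Z → Vo (0.5292 L mol⁻¹ h⁻¹)

The main reason for the shortfall was the passing of two Z into Vo: the epsilon flask without that step reached >99.9 %. The first half-life of Z by this step alone was 2.36 h at the theta charge and 0.964 h at the epsilon charge, so the larger charge raised the count from 0.635 to just 1.01. In the epsilon flask without L + Q → Xa + Q, where Z still went, G reached 61.6 %, a count of 1.38.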